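## Retrosynthetic overview
1. The formate ester goes on last. The C6–C7 bond comes from a catalyst-controlled hydroxymethylation of the cross-conjugated silyl dienol ether of a bicyclic enone acid.
2. Ring B is the only ring that is built, and it is closed late. The enone acid comes from an acyclic 1,5-diketo ester by intramolecular aldol condensation, which forms C2=C3.
3. The 1,5-diketone comes from a Mukaiyama–Michael union (C4–C5) of a ring A methyl ketone with a vinyl ketone. The vinyl ketone comes from acryloyl chloride and a chiral-pool zinc homoenolate (C1–C2), which brings in Cα.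
4. The key disconnection is Cq–C3. The methyl ketone comes from 3-methylcyclohex-2-enone and a masked acetyl anion (an α-silylvinyl aluminium). This joins an acyl carbon to an enone β-carbon, two natural acceptor sites, and sets the quaternary centre.
5. Ring A is bought as the enone. Its ketone first serves as the acceptor handle and is then converted into the gem-dimethyl group.

Atom labels: in ring B, C1 is the C=O, C2 bears Cα (the CH(CH3)CO2H carbon), C3 bears Cq of ring A, and C4–C6 follow round the ring. C7 is the CH2O carbon on C6. The target is (Cα R, Cq S, C6 S).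

Assumption: the sense of induction of the chiral ligand in step 1 is taken from the closest reported substrates. If the opposite sense is found, the ligand antipode is used. The sense of induction in step 8 is not assigned in advance.

## Route

Step 1
Reactants: 1 3-methylcyclohex-2-en-1-one; 2 ethynyl(trimethyl)silane
Product: 4 (3S)-3-methyl-3-[1-(trimethylsilyl)ethenyl]cyclohexan-1-one, via vinylalane 3 (not isolated)
Conditions: 2, i-Bu2AlH, hexanes–THF, 55 °C, 2 h; then 1, Cu(OTf)2 (5 mol %), chiral sulfonate-bearing imidazolinium NHC precursor premetalated with Ag2O (2.5 mol %), THF, −15 to 22 °C; H2O quench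
Reagents that add atoms: none
Why: Hydroalumination places Al on the silyl-bearing carbon, and the resulting α-silylvinyl aluminium (a masked acetyl anion) undergoes the known copper–NHC-catalysed enantioselective conjugate addition to β-methyl cyclic enones, so the future C3 carbonyl carbon bonds to the enone β-carbon while the chiral copper complex selects the enone face that gives the S quaternary centre.

Step 2
Reactants: 4 (3S)-3-methyl-3-[1-(trimethylsilyl)ethenyl]cyclohexan-1-one
Product: 5 trimethyl{1-[(1S)-1,3,3-trimethylcyclohexyl]ethenyl}silane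
Conditions: TiCl4 (2.2 equiv), ZnMe2 (2.2 equiv), CH2Cl2, −40 °C; add 4; warm to 23 °C; cold aq NaHCO3
Reagents that add atoms: dimethylzinc, C[Zn]C (both methyl groups, delivered through Me2TiCl2)
Why: In this Reetz geminal dimethylation, Me2TiCl2 adds once to the ketone, the tertiary titanium alkoxide ionises and captures the second methyl, and C=O becomes CMe2 in one operation without touching the quaternary centre or the hindered, weakly nucleophilic vinylsilane.

Step 3
Reactants: 5 trimethyl{1-[(1S)-1,3,3-trimethylcyclohexyl]ethenyl}silane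
Product: 7 1-[(1S)-1,3,3-trimethylcyclohexyl]ethan-1-one, via epoxysilane 6 (not isolated)
Conditions: mCPBA, Na2HPO4, CH2Cl2, 0 to 23 °C; then H2SO4 (20 % aq)–MeOH, 60 °C
Reagents that add atoms: mCPBA, OOC(=O)c1cccc(Cl)c1 (oxygen of 6); water, O (carbonyl oxygen of 7)
Why: This is a Stork–Colvin unmasking, in which Prilezhaev epoxidation of the vinylsilane, acid opening at the silyl-bearing carbon and Peterson-type loss of Me3SiOH give the enol of the methyl ketone, and Cq carries no hydrogen so it cannot epimerise.

Step 4
Reactants: 8 methyl (2S)-3-bromo-2-methylpropanoate; 9 prop-2-enoyl chloride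
Product: 11 methyl (2R)-2-methyl-4-oxohex-5-enoate, via zinc homoenolate 10 (not isolated)
Conditions: Zn dust, LiCl, THF, 40 °C; then 9, Pd(PPh3)4 (2 mol %), THF, 0 to 23 °C; BHT, used at once
Reagents that add atoms: none
Why: Zinc insertion gives a chelate-stabilised ester homoenolate whose stereocentre takes no part in the reaction, and Negishi-type acylation under zerovalent palladium (Tamaru conditions) joins this nucleophilic β-carbon to the acyl chloride, so Cα comes unchanged from the chiral pool and only its descriptor changes from S to R.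

Step 5
Reactants: 7 1-[(1S)-1,3,3-trimethylcyclohexyl]ethan-1-one; 11 methyl (2R)-2-methyl-4-oxohex-5-enoate
Product: 14 methyl (2R)-2-methyl-4,8-dioxo-8-[(1S)-1,3,3-trimethylcyclohexyl]octanoate, via enol silane 12 (not isolated), via Michael adduct enol silane 13 (not isolated)
Conditions: 7, Me3SiOTf (1.5 equiv), i-Pr2NEt (1.1 equiv), CH2Cl2, 0 °C; then 11, −78 °C; 1 M HCl work-up
Reagents that add atoms: none
Why: Ketone 7 can enolise only toward its methyl group, so soft enolisation gives a single unhindered enol silane that adds to the vinyl ketone in a Me3SiOTf-catalysed Mukaiyama–Michael reaction under non-basic conditions that leave Cα untouched.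

Step 6
Reactants: 14 methyl (2R)-2-methyl-4,8-dioxo-8-[(1S)-1,3,3-trimethylcyclohexyl]octanoate
Product: 16 (2R)-2-{6-oxo-2-[(1S)-1,3,3-trimethylcyclohexyl]cyclohex-1-en-1-yl}propanoic acid, via diketo carboxylate 15 (not isolated)
Conditions: KOH (4 equiv), MeOH–H2O 4:1, 23 °C, 2 h; then 65 °C, 12 h; 1 M HCl to pH 3
Reagents that add atoms: potassium hydroxide, [K+].[OH-] (its oxygen ends in the carboxyl group)
Why: Fast saponification turns the ester into a carboxylate that shields Cα–H from enolisation, and the Robinson-type intramolecular aldol condensation that follows has only one possible six-membered closure (C2 onto the C3 ketone, as in Wieland–Miescher-type closures next to a quaternary carbon), which gives the tetrasubstituted enone.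

Step 7
Reactants: 16 (2R)-2-{6-oxo-2-[(1S)-1,3,3-trimethylcyclohexyl]cyclohex-1-en-1-yl}propanoic acid
Product: 17 trimethylsilyl (2R)-2-{6-[(trimethylsilyl)oxy]-2-[(1S)-1,3,3-trimethylcyclohexyl]cyclohexa-1,5-dien-1-yl}propanoate
Conditions: LiN(i-Pr)2 (2.4 equiv), THF, −78 °C; Me3SiCl (3 equiv), −78 to 0 °C; pentane, filter, concentrate
Reagents that add atoms: chlorotrimethylsilane, C[Si](C)(C)Cl
Why: After the acid is deprotonated, kinetic enolisation of the cyclohexenone takes place at the unhindered α′ carbon C6 rather than at C4 or at the carboxylate-deactivated Cα, and O-silylation traps the cross-conjugated dienolate (kinetic silyl enol ether formation).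

Step 8
Reactants: 17 trimethylsilyl (2R)-2-{6-[(trimethylsilyl)oxy]-2-[(1S)-1,3,3-trimethylcyclohexyl]cyclohexa-1,5-dien-1-yl}propanoate
Product: 18 (2R)-2-{(5S)-5-(hydroxymethyl)-6-oxo-2-[(1S)-1,3,3-trimethylcyclohexyl]cyclohex-1-en-1-yl}propanoic acid
Conditions: Sc(OTf)3 (10 mol %), C2-symmetric 6,6'-bis(1-hydroxy-2,2-dimethylpropyl)-2,2'-bipyridine (12 mol %, the enantiomer that delivers the S centre at C6), aq HCHO (37 %, 5 equiv), DME–H2O 9:1, −20 °C
Reagents that add atoms: formaldehyde, C=O
Why: In this Kobayashi-type asymmetric aqueous Mukaiyama aldol hydroxymethylation, the scandium–bipyridine complex binds formaldehyde and directs it to one face of the nearly flat dienol silane at C6, so the S centre is set by the catalyst (the resident centres are remote) under near-neutral conditions that neither epimerise C6 nor eliminate the β-hydroxy group.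

Step 9
Reactants: 18 (2R)-2-{(5S)-5-(hydroxymethyl)-6-oxo-2-[(1S)-1,3,3-trimethylcyclohexyl]cyclohex-1-en-1-yl}propanoic acid
Product: 19 (2R)-2-{(5S)-5-[(formyloxy)methyl]-6-oxo-2-[(1S)-1,3,3-trimethylcyclohexyl]cyclohex-1-en-1-yl}propanoic acid
Conditions: HCO2H (98 %, as solvent), 23 °C, 8 h; evaporate below 25 °C
Reagents that add atoms: formic acid, O=CO
Why: Fischer-type self-catalysed formylation in excess formic acid esterifies only the primary alcohol, leaves the carboxylic acid free and uses no base, so β-elimination and epimerisation at C6 or Cα are avoided.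

## Compound list
1 | 3-methylcyclohex-2-en-1-one | CC1=CC(=O)CCC1 | starting material
2 | ethynyl(trimethyl)silane | C#C[Si](C)(C)C | starting material
3 | bis(2-methylpropyl)[1-(trimethylsilyl)ethenyl]aluminium | C=C([Si](C)(C)C)[Al](CC(C)C)CC(C)C | intermediate
4 | (3S)-3-methyl-3-[1-(trimethylsilyl)ethenyl]cyclohexan-1-one | C=C([Si](C)(C)C)[C@@]1(C)CCCC(=O)C1 | intermediate
5 | trimethyl{1-[(1S)-1,3,3-trimethylcyclohexyl]ethenyl}silane | C=C([Si](C)(C)C)[C@@]1(C)CCCC(C)(C)C1 | intermediate
6 | trimethyl{2-[(1S)-1,3,3-trimethylcyclohexyl]oxiran-2-yl}silane (oxirane carbon unassigned) | C[Si](C)(C)C1(CO1)[C@@]2(C)CCCC(C)(C)C2 | intermediate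
7 | 1-[(1S)-1,3,3-trimethylcyclohexyl]ethan-1-one | CC(=O)[C@@]1(C)CCCC(C)(C)C1 | intermediate
8 | methyl (2S)-3-bromo-2-methylpropanoate | C[C@@H](C(=O)OC)CBr | starting material
9 | prop-2-enoyl chloride | C=CC(=O)Cl | starting material
10 | bromo[(2S)-3-methoxy-2-methyl-3-oxopropyl]zinc | C[C@@H](C(=O)OC)C[Zn]Br | intermediate
11 | methyl (2R)-2-methyl-4-oxohex-5-enoate | C[C@@H](C(=O)OC)CC(=O)C=C | intermediate
12 | trimethyl({1-[(1S)-1,3,3-trimethylcyclohexyl]ethenyl}oxy)silane | C=C(O[Si](C)(C)C)[C@@]1(C)CCCC(C)(C)C1 | intermediate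
13 | methyl (2R)-2-methyl-8-oxo-4-[(trimethylsilyl)oxy]-8-[(1S)-1,3,3-trimethylcyclohexyl]oct-4-enoate (alkene geometry unassigned) | C[C@@H](C(=O)OC)CC(O[Si](C)(C)C)=CCCC(=O)[C@@]1(C)CCCC(C)(C)C1 | intermediate
14 | methyl (2R)-2-methyl-4,8-dioxo-8-[(1S)-1,3,3-trimethylcyclohexyl]octanoate | C[C@@H](C(=O)OC)CC(=O)CCCC(=O)[C@@]1(C)CCCC(C)(C)C1 | intermediate
15 | potassium (2R)-2-methyl-4,8-dioxo-8-[(1S)-1,3,3-trimethylcyclohexyl]octanoate | C[C@@H](C(=O)[O-])CC(=O)CCCC(=O)[C@@]1(C)CCCC(C)(C)C1.[K+] | intermediate
16 | (2R)-2-{6-oxo-2-[(1S)-1,3,3-trimethylcyclohexyl]cyclohex-1-en-1-yl}propanoic acid | C[C@@H](C(=O)O)C1=C([C@@]2(C)CCCC(C)(C)C2)CCCC1=O | intermediate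
17 | trimethylsilyl (2R)-2-{6-[(trimethylsilyl)oxy]-2-[(1S)-1,3,3-trimethylcyclohexyl]cyclohexa-1,5-dien-1-yl}propanoate | C[C@@H](C(=O)O[Si](C)(C)C)C1=C([C@@]2(C)CCCC(C)(C)C2)CCC=C1O[Si](C)(C)C | intermediate
18 | (2R)-2-{(5S)-5-(hydroxymethyl)-6-oxo-2-[(1S)-1,3,3-trimethylcyclohexyl]cyclohex-1-en-1-yl}propanoic acid | C[C@@H](C(=O)O)C1=C([C@@]2(C)CCCC(C)(C)C2)CC[C@@H](CO)C1=O | intermediate
19 | (2R)-2-{(5S)-5-[(formyloxy)methyl]-6-oxo-2-[(1S)-1,3,3-trimethylcyclohexyl]cyclohex-1-en-1-yl}propanoic acid | C[C@@H](C(=O)O)C1=C([C@@]2(C)CCCC(C)(C)C2)CC[C@@H](COC=O)C1=O | target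

## Step count and risks
Total steps: 9. Longest linear sequence: 8 (steps 1, 2, 3, 5, 6, 7, 8, 9). Step 4 is the side branch.

**Most likely to fail, first: step 6.** The aldol closure has to attack a ketone next to Cq and creates a crowded tetrasubstituted enone, so the equilibrium may stay on the open side.
- The fallback sets out from 14 and comes back at 16. It keeps the ester and uses it as an irreversible trap.
- Heating 14 with p-TsOH in toluene lets the enol aldol adduct lactonise at once onto the methyl ester. This gives the cis-fused keto lactone (3R)-3-methyl-7a-[(1S)-1,3,3-trimethylcyclohexyl]hexahydro-1-benzofuran-2,4-dione F4.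
- The lactone is then opened by DBU in CH2Cl2. E1cB expulsion of the carboxylate from C3 delivers 16 directly.

**Second: step 8.** The free carboxylic acid released in the aqueous medium may bind scandium and erode facial control, and this dienol silane lies outside the reported scope.
- The fallback sets out from 17 and comes back at 18. It gives up catalyst control in favour of separating diastereomers and recycling.
- Sc(OTf)3 alone with aqueous formaldehyde gives 18 together with its epimer (2R)-2-{(5R)-5-(hydroxymethyl)-6-oxo-2-[(1S)-1,3,3-trimethylcyclohexyl]cyclohex-1-en-1-yl}propanoic acid F5.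
- The two are diastereomers and are separated by chromatography or by crystallising an amine salt.
- F5 is re-equilibrated at C6 with a catalytic amount of DBU at 0 °C and resubmitted to the separation.

**Third: step 2.** The tertiary cation of the Reetz reaction may eliminate, or may be intercepted by the vinylsilane.
- The fallback sets out from 4 and comes back at 7, replacing steps 2 and 3 with a cation-free sequence.
- Compound 4 is unmasked first (mCPBA, then H2SO4–MeOH) to (3S)-3-acetyl-3-methylcyclohexan-1-one F1.
- One equivalent of Ph3P=CH2 methylenates only the unhindered ring ketone, giving 1-[(1S)-1-methyl-3-methylidenecyclohexyl]ethan-1-one F2.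
- ZnEt2 and CH2I2 cyclopropanate the alkene, giving 1-[(5S)-5-methylspiro[2.5]octan-5-yl]ethan-1-one F3.
- Hydrogenolysis with H2 over PtO2 in AcOH opens the cyclopropane to the gem-dimethyl group of 7.

## Further compounds
F1 | step 2 | (3S)-3-acetyl-3-methylcyclohexan-1-one | CC(=O)[C@@]1(C)CCCC(=O)C1
F2 | step 2 | 1-[(1S)-1-methyl-3-methylidenecyclohexyl]ethan-1-one | CC(=O)[C@@]1(C)CCCC(=C)C1
F3 | step 2 | 1-[(5S)-5-methylspiro[2.5]octan-5-yl]ethan-1-one | CC(=O)[C@@]1(C)CCCC2(CC2)C1
F4 | step 6 | (3R)-3-methyl-7a-[(1S)-1,3,3-trimethylcyclohexyl]hexahydro-1-benzofuran-2,4-dione (cis-fused, ring-fusion centres unassigned and erased on opening) | C[C@H]1C(=O)OC2([C@@]3(C)CCCC(C)(C)C3)CCCC(=O)C12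
F5 | step 8 | (2R)-2-{(5R)-5-(hydroxymethyl)-6-oxo-2-[(1S)-1,3,3-trimethylcyclohexyl]cyclohex-1-en-1-yl}propanoic acid | C[C@@H](C(=O)O)C1=C([C@@]2(C)CCCC(C)(C)C2)CC[C@H](CO)C1=O
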